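**Remark.** The target has no stereocentre or other stereogenic element, so it is one achiral compound and no step has to control configuration. Ring positions are given in flavone numbering (O1, C2, C3, C4, C4a, C5–C8, C8a).

**Retrosynthetic overview**
1. Target 11 ⇐ 10 by methylation of the free 8-OH; the 5-OH, hydrogen-bonded to C4=O, is left alone.
2. 10 ⇐ 7 by forming O1–C8a. Ring A has its oxygens at C5 and C8 para to each other, so it is a hydroquinone; in its quinone form 8, C8a (next to the acyl-bearing C4a) is electrophilic and the enol oxygen on C2 closes the pyranone ring C onto it.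
3. 7 ⇐ 6 by neutral O-debenzylation; 6 ⇐ 4 + 5 by crossed Claisen condensation (C2–C3 bond).
4. 4 ⇐ 3 ⇐ 1 by acetylation para to the methoxy group (C4–C4a bond) and bis-benzylation.
5. Ring order: rings A and B are bought; ring C is the only ring made, in step 5.

Key step: step 5

**Route**

Step 1
Reactants: 1 2-methoxyhydroquinone
Product: 3 1-(2,5-dihydroxy-4-methoxyphenyl)ethan-1-one, via difluoroboron chelate 2 (not isolated)
Conditions: AcOH, BF3·OEt2 (3 equiv), 90 °C, Ar; then 10% aq. NaOAc, rt
Reagents that add atoms: acetic acid, CC(=O)O
Why: Friedel–Crafts (Nencki-type) C-acylation should go to C5 of 1, the position ortho to a hydroxyl and para to the methoxy group, and the O,O-difluoroboron chelate 2 of the o-hydroxy ketone, which deactivates the ring against a second acylation, is hydrolysed in the aqueous work-up.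

Step 2
Reactants: 3 1-(2,5-dihydroxy-4-methoxyphenyl)ethan-1-one
Product: 4 1-[2,5-bis(benzyloxy)-4-methoxyphenyl]ethan-1-one
Conditions: BnBr (2.4 equiv), K2CO3 (3 equiv), DMF, 70 °C, Ar
Reagents that add atoms: benzyl bromide, BrCc1ccccc1
Why: Williamson etherification of both phenoxides, with heating in DMF to carry along the carbonyl-chelated 2-hydroxyl; benzyl is chosen because it can later be removed under neutral conditions.

Step 3
Reactants: 4 1-[2,5-bis(benzyloxy)-4-methoxyphenyl]ethan-1-one; 5 methyl 2,4-dimethoxybenzoate
Product: 6 1-[2,5-bis(benzyloxy)-4-methoxyphenyl]-3-(2,4-dimethoxyphenyl)propane-1,3-dione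
Conditions: NaH (2.5 equiv), THF, reflux; then cold 1 M HCl
Reagents that add atoms: none
Why: Crossed Claisen condensation in which 4 is the only enolisable partner, ester 5 cannot self-condense, and deprotonation of the 1,3-diketone to its sodium enolate drives the equilibrium to 6.

Step 4
Reactants: 6 1-[2,5-bis(benzyloxy)-4-methoxyphenyl]-3-(2,4-dimethoxyphenyl)propane-1,3-dione
Product: 7 1-(2,5-dihydroxy-4-methoxyphenyl)-3-(2,4-dimethoxyphenyl)propane-1,3-dione
Conditions: H2 (1 atm), 10% Pd/C, EtOAc, rt; filtration and concentration under Ar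
Reagents that add atoms: none
Why: Hydrogenolysis of aryl benzyl ethers on Pd/C is normally faster than reduction of a chelated, enolised diaryl 1,3-diketone, and the neutral medium leaves the o-hydroxyaryl diketone uncyclised; 7 is taken on at once under argon.

Step 5
Reactants: 7 1-(2,5-dihydroxy-4-methoxyphenyl)-3-(2,4-dimethoxyphenyl)propane-1,3-dione
Product: 10 5,8-dihydroxy-7,2',4'-trimethoxyflavone, via acylquinone 8 (not isolated), via oxa-Michael adduct 9 (not isolated)
Conditions: undivided cell, graphite anode, Pt cathode, constant current at the first anodic wave of 7 (≥2 F/mol, to consumption of 7), MeCN–0.1 M aq. sodium phosphate pH 7 (1:1), 5 mM, Ar, rt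
Reagents that add atoms: none
Why: Proposed new method: two-electron anodic oxidation of the hydroquinone ring of 7 at carbon should give acylquinone 8, in which C8a is the β-carbon of both the C5 quinone carbonyl and the side-chain C4 carbonyl, while C6 is deactivated by the vinylogous-ester 7-OMe and out of reach of the tether; the enol(ate) oxygen on C2 then adds to C8a, forming O1–C8a in a 6-endo-trig oxa-Michael closure (equally an oxa-6π electrocyclisation of the O=C2–C3=C4–C4a=C8a oxatriene tautomer) to give 9, and loss of the C8a proton re-aromatises ring A to 10. The closest known reaction types are ECEC electrosyntheses in which anodically generated quinones are trapped in situ by 1,3-dicarbonyl nucleophiles, and oxa-Michael additions of alcohols to 2-acylbenzoquinones. No lasting stereocentre is formed, since the C8a centre of racemic 9 is erased on tautomerisation. The step needs closure through the enol oxygen at C8a instead of dehydrative closure through the C5 oxygen; at the quinone level the C5 oxygen is a carbonyl and cannot act as a nucleophile, and the buffered neutral medium at rt suppresses acid-catalysed cyclodehydration of unoxidised 7. High dilution should keep intermolecular C-addition of a second diketone to 8 slow, and over-oxidation of 10 should be reversible because its oxidised form is reduced again by remaining 7 or at the cathode.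

Step 6
Reactants: 10 5,8-dihydroxy-7,2',4'-trimethoxyflavone
Product: 11 5-hydroxy-2',4',7,8-tetramethoxyflavone
Conditions: MeI (1.1 equiv), K2CO3 (1.2 equiv), degassed acetone, 45 °C, Ar
Reagents that add atoms: methyl iodide, CI
Why: Williamson O-methylation with about one equivalent of MeI should take the free, more acidic 8-hydroxyl, while the 5-hydroxyl, locked in a hydrogen bond to the C4 carbonyl, is known to resist such mild conditions; exclusion of air protects the electron-rich phenoxide.

**Compound list**
1 | 2-methoxyhydroquinone (2-methoxybenzene-1,4-diol) | COc1cc(O)ccc1O | starting material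
2 | O,O-difluoroboron chelate of 3 (2,2-difluoro-6-hydroxy-7-methoxy-4-methyl-1,3,2-benzodioxaborinine, zwitterionic chelate) | CC1=[O+][B-](F)(F)Oc2cc(OC)c(O)cc21 | intermediate
3 | 1-(2,5-dihydroxy-4-methoxyphenyl)ethan-1-one | CC(=O)c1cc(O)c(OC)cc1O | intermediate
4 | 1-[2,5-bis(benzyloxy)-4-methoxyphenyl]ethan-1-one | CC(=O)c1cc(OCc2ccccc2)c(OC)cc1OCc1ccccc1 | intermediate
5 | methyl 2,4-dimethoxybenzoate | COC(=O)c1ccc(OC)cc1OC | starting material
6 | 1-[2,5-bis(benzyloxy)-4-methoxyphenyl]-3-(2,4-dimethoxyphenyl)propane-1,3-dione | COc1ccc(C(=O)CC(=O)c2cc(OCc3ccccc3)c(OC)cc2OCc2ccccc2)c(OC)c1 | intermediate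
7 | 1-(2,5-dihydroxy-4-methoxyphenyl)-3-(2,4-dimethoxyphenyl)propane-1,3-dione | COc1ccc(C(=O)CC(=O)c2cc(O)c(OC)cc2O)c(OC)c1 | intermediate
8 | 2-[3-(2,4-dimethoxyphenyl)-3-oxopropanoyl]-5-methoxycyclohexa-2,5-diene-1,4-dione (acylquinone) | COc1ccc(C(=O)CC(=O)C2=CC(=O)C(OC)=CC2=O)c(OC)c1 | intermediate
9 | 2-(2,4-dimethoxyphenyl)-5-hydroxy-7-methoxy-8aH-chromene-4,8-dione (racemic, transient C8a centre) | COc1ccc(C2=CC(=O)C3=C(O)C=C(OC)C(=O)C3O2)c(OC)c1 | intermediate
10 | 5,8-dihydroxy-7,2',4'-trimethoxyflavone (2-(2,4-dimethoxyphenyl)-5,8-dihydroxy-7-methoxy-4H-chromen-4-one) | COc1ccc(-c2cc(=O)c3c(O)cc(OC)c(O)c3o2)c(OC)c1 | intermediate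
11 | 5-hydroxy-2',4',7,8-tetramethoxyflavone (2-(2,4-dimethoxyphenyl)-5-hydroxy-7,8-dimethoxy-4H-chromen-4-one) | COc1ccc(-c2cc(=O)c3c(O)cc(OC)c(OC)c3o2)c(OC)c1 | target

**Totals**
Total step count: 6. Longest linear sequence: 6 steps (1 → 3 → 4 → 6 → 7 → 10 → 11).

**Steps most likely to fail**

Step 5 (new method). The electrogenerated acylquinone may be intercepted by water or by the nucleophilic carbon of a second diketone molecule before the enol oxygen closes. The product ring may also be oxidised further and then trapped at C6, or the anode may foul by oligomer deposition. The fallback uses known chemistry and does not pass through 7; it sets out from ester 5 and returns at 10. Ester 5 is condensed (NaH, THF, reflux) with commercial 2',6'-dihydroxy-4'-methoxyacetophenone F1 to give 1-(2,6-dihydroxy-4-methoxyphenyl)-3-(2,4-dimethoxyphenyl)propane-1,3-dione F2. Cyclodehydration (H2SO4, AcOH, 90 °C) is unambiguous because the two ortho hydroxyls are equivalent, and should give 5-hydroxy-7,2',4'-trimethoxyflavone F3. Elbs persulfate oxidation (K2S2O8, aq. KOH/pyridine, 10–20 °C) should introduce oxygen para to the 5-oxido group as potassium 5-hydroxy-7,2',4'-trimethoxyflavon-8-yl sulfate F4. Hydrolysis (aq. HCl, Na2SO3, 90 °C) should then deliver 10, which enters step 6.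

Step 6. Methylation may also reach the chelated 5-hydroxyl, or the electron-rich dihydroxy ring may be oxidised by adventitious air under base. The fallback sets out from 10 and returns at 11. Exhaustive methylation (excess Me2SO4, K2CO3, acetone, reflux, Ar) should give 5,7,8,2',4'-pentamethoxyflavone F5. BCl3 (CH2Cl2, −78 → 0 °C) should then cleave only the peri 5-methoxy group through its boron chelate with the C4 carbonyl, giving 11.

Step 4. The enolised diketone may be reduced along with the benzyl ethers, cleavage of the hindered 2-benzyloxy group may stall, or 7 may cyclodehydrate through its ortho hydroxyl on acidic catalyst residues. The fallback drops the protecting groups; it sets out from 3 and returns at 7. The trilithio derivative of 3 (LiHMDS, 4.2 equiv, THF, −78 °C) is C-acylated with commercial 2,4-dimethoxybenzoyl chloride (1 equiv, −78 °C → rt) and quenched with cold dilute acid to give 7 directly. This is the known polyanion acylation of hydroxyacetophenones and makes no new compound (F0).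

**Further compounds**
F1 | step 5 | 2',6'-dihydroxy-4'-methoxyacetophenone | CC(=O)c1c(O)cc(OC)cc1O
F2 | step 5 | 1-(2,6-dihydroxy-4-methoxyphenyl)-3-(2,4-dimethoxyphenyl)propane-1,3-dione | COc1ccc(C(=O)CC(=O)c2c(O)cc(OC)cc2O)c(OC)c1
F3 | step 5 | 5-hydroxy-7,2',4'-trimethoxyflavone | COc1ccc(-c2cc(=O)c3c(O)cc(OC)cc3o2)c(OC)c1
F4 | step 5 | potassium 5-hydroxy-7,2',4'-trimethoxyflavon-8-yl sulfate | COc1ccc(-c2cc(=O)c3c(O)cc(OC)c(OS(=O)(=O)[O-])c3o2)c(OC)c1.[K+]
F5 | step 6 | 5,7,8,2',4'-pentamethoxyflavone | COc1ccc(-c2cc(=O)c3c(OC)cc(OC)c(OC)c3o2)c(OC)c1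
F0 | step 4 | none | none
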